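**Plan**

1. Labels: the seven-membered ring runs Ca (CH on ring C, the phenol that carries the stilbene link), Cb (CH bearing 4-hydroxyphenyl ring E), two carbons of resorcinol ring F, Cc (CH shared with the dihydrofuran), two carbons of ring D. Cd is the O–CH of the dihydrofuran and bears 4-hydroxyphenyl ring G.
2. Enabling feature: G–Cd–Cc–F is a masked (E)-4-hydroxystilbene. Cc sits on the ring D carbon that is ortho to the oxygen bound to Cd and para to the free ring D hydroxyl. Both bonds to ring D (C–Cc and O–Cd) can therefore come from one phenol oxidation of an open tetraarylethane.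
3. Cuts, in retrosynthetic order: eight O–CH3 bonds; the ring C–CH(stilbene) bond (Heck), which frees a 4-vinyl-2,3-diarylbenzofuran; D–Cc and O–Cd together; Cb–ring F; Cb–ring E; H–Ca and O–Cb across a 1,1-diarylethene; Ca–ring D.
4. Forward: rings C and D are joined at Ca, then Cb is added and takes up ring E. Ring F arrives with its silyloxystyryl arm, and the seven-membered ring and the dihydrofuran then close in a single oxidation. The benzofuran is built separately (furan ring by cyclodehydration) and joined last.
5. Stereochemistry: Ca (R) comes from a cobalt-catalysed asymmetric hydroboration. Cb (S) comes from Ca by face-selective capture of a benzylic cation. Cc (S) comes from the Ca/Cb pair in the folded precursor. Cd (S) comes from reversible closure to the trans-dihydrofuran. The E-alkenes come from pterostilbene and from the Heck step.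

Key step: step 8

Assumption: the antipode of the iminopyridine-oxazoline ligand that delivers hydride to the alkene face giving the R boronic ester is used; both antipodes are accessible from commercial (S)- or (R)-tert-leucinol.

**Step 1**
Reactants: 1 5-bromoresorcinol
Product: 2 1-bromo-3,5-bis(triisopropylsilyloxy)benzene
Conditions: TIPSCl, imidazole, DMF, rt
Reagents that add atoms: triisopropylsilyl chloride, CC(C)[Si](Cl)(C(C)C)C(C)C
Why: Standard phenol silylation; the bulky TIPS ethers should survive organolithium, borane, perborate and mild acid, damp the nucleophilicity of ring D during the later cation chemistry and leave with fluoride in one operation.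

**Step 2**
Reactants: 2 1-bromo-3,5-bis(triisopropylsilyloxy)benzene; 3 1-(5-bromo-2-methoxyphenyl)ethan-1-one
Product: 6 1-(5-bromo-2-methoxyphenyl)-1-[3,5-bis(triisopropylsilyloxy)phenyl]ethene, via aryllithium 4 (not isolated), via tertiary carbinol 5 (not isolated)
Conditions: n-BuLi, THF, −78 °C; then 3, −78 to −20 °C; H2O; TsOH·H2O (cat.), toluene, 50 °C
Reagents that add atoms: n-butyllithium, [Li]CCCC (lithium only as far as 4)
Why: Bromine–lithium exchange, 1,2-addition of the aryllithium to the methyl ketone and acid-catalysed E1 dehydration of the doubly benzylic tertiary alcohol; carbonyl addition at −78 °C should outrun exchange with the ring C bromide, and only one alkene can form.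

**Step 3**
Reactants: 6 1-(5-bromo-2-methoxyphenyl)-1-[3,5-bis(triisopropylsilyloxy)phenyl]ethene
Product: 8 (R)-2-(5-bromo-2-methoxyphenyl)-2-[3,5-bis(triisopropylsilyloxy)phenyl]ethan-1-ol, via boronic ester 7 (not isolated)
Conditions: CoCl2 (cat.), chiral iminopyridine-oxazoline ligand (cat.), NaBHEt3 (cat.), HBpin, THF, rt; then NaBO3·4H2O, THF/H2O, rt
Reagents that add atoms: pinacolborane, [H]B1OC(C)(C)C(C)(C)O1 (boron and pinacol only as far as 7); sodium perborate, [Na+].[O-]OB=O (the hydroxyl oxygen)
Why: Anti-Markovnikov asymmetric hydroboration of a 1,1-disubstituted aryl alkene by a ligated cobalt hydride, then C–B oxidation at the CH2 group: the ortho-methoxy group twists ring C out of the alkene plane, so the catalyst can tell the two aryl groups apart when hydride goes to Ca, which sets Ca as R, and aryl bromides and silyl ethers are tolerated by this catalyst class.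

**Step 4**
Reactants: 8 (R)-2-(5-bromo-2-methoxyphenyl)-2-[3,5-bis(triisopropylsilyloxy)phenyl]ethan-1-ol; 9 4-methoxyphenylmagnesium bromide
Product: 11 (2R)-2-(5-bromo-2-methoxyphenyl)-1-(4-methoxyphenyl)-2-[3,5-bis(triisopropylsilyloxy)phenyl]ethan-1-ol (both carbinol epimers), via aldehyde 10 (not isolated)
Conditions: Dess–Martin periodinane, NaHCO3, CH2Cl2, 0 °C; filter, concentrate cold; then added to 9 (3 equiv), THF, −78 °C; H2O
Reagents that add atoms: none
Why: Buffered, amine-free Dess–Martin oxidation and immediate Grignard addition: the 2,2-diarylacetaldehyde enolises easily, so it is neither chromatographed nor warmed and meets an excess of the nucleophile at −78 °C, which should keep Ca intact, while the new carbinol centre forms as a Felkin–Anh-biased mixture that does not matter because it is ionised in step 6.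

**Step 5**
Reactants: 12 pterostilbene
Product: 13 (E)-[4-(3,5-dimethoxystyryl)phenoxy]triisopropylsilane
Conditions: TIPSCl, imidazole, DMF, rt
Reagents that add atoms: triisopropylsilyl chloride, CC(C)[Si](Cl)(C(C)C)C(C)C
Why: Phenol silylation that masks the only acidic and oxidisable group of the stilbene and lowers the nucleophilicity of its alkene for the cation chemistry of step 6.

**Step 6**
Reactants: 11 (2R)-triarylethanol; 13 (E)-[4-(3,5-dimethoxystyryl)phenoxy]triisopropylsilane
Product: 14 (1R,2S)-1-(5-bromo-2-methoxyphenyl)-1-[3,5-bis(triisopropylsilyloxy)phenyl]-2-(4-methoxyphenyl)-2-{2,4-dimethoxy-6-[(E)-4-(triisopropylsilyloxy)styryl]phenyl}ethane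
Conditions: 13 (2 equiv), Bi(OTf)3 (5 mol %), CH2Cl2/MeNO2, −20 °C
Reagents that add atoms: none
Why: Diastereoselective Friedel–Crafts alkylation through an alpha-branched 4-methoxybenzyl cation: Bi(OTf)3 ionises either carbinol epimer, 1,3-allylic strain holds Ca–H in the plane of the cation, the ortho-methoxy ring C (the bulkier aryl group and a through-space donor to the cationic carbon) screens one face, and 13 enters from the ring D side through the carbon para to one methoxy and ortho to the other, the usual site of electrophilic attack on 3,5-dimethoxystilbenes, which sets Cb as S, while the TIPS groups keep ring D from competing and the weak acid and low temperature disfavour proton loss from Ca.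

**Step 7**
Reactants: 14 tris-TIPS tetraarylethane
Product: 15 5-[(1R,2S)-1-(5-bromo-2-methoxyphenyl)-2-{2-[(E)-4-hydroxystyryl]-4,6-dimethoxyphenyl}-2-(4-methoxyphenyl)ethyl]benzene-1,3-diol
Conditions: TBAF, AcOH, THF, 0 °C
Reagents that add atoms: none
Why: Fluoride cleavage of the three aryl silyl ethers in one operation; acetic acid keeps the air-sensitive resorcinol and 4-hydroxystilbene as neutral phenols, and methyl ethers, bromide, alkene and both stereocentres are untouched.

**Step 8**
Reactants: 15 open tetraarylethane triphenol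
Product: 17 ring-closed bromide: dibenzo-fused seven-membered ring annulated to a trans-2-(4-hydroxyphenyl)-2,3-dihydrofuran on ring D (Ca R; Cb S; Cc S; Cd S), via quinone methide 16 (not isolated)
Conditions: FeCl3·6H2O (2.2 equiv), acetone, 1 mM (slow addition of 15), rt, argon
Reagents that add atoms: none
Why: Proposed new method: FeCl3·6H2O should take an electron and a proton from the only conjugated free phenol (ring G), which puts spin density, and after the second electron transfer cationic character, on Cc, the alkene carbon far from ring G; the ring D carbon next to the Ca-bearing carbon (ortho to one hydroxyl, para to the other) bonds to Cc and rearomatises to p-quinone methide 16, whose carbon Cd is then captured by the adjacent ring D hydroxyl. The closest known reaction types are the FeCl3·6H2O dimerisation of resveratrol to epsilon-viniferin and intermolecular oxidative phenol–alkene [3+2] annulations to dihydrobenzofurans, neither of which closes a carbocycle in the same event. The seven-membered ring closes 7-exo-trig (Cd stays outside the new ring) and the dihydrofuran 5-exo-trig onto the exocyclic C=C of the quinone methide. Cc is controlled by the preset Ca/Cb pair: Cb–H lies in the plane of ring F, ring E covers one face of the arm, Ca carries ring D to the other face, and the arm reacts through the rotamer that turns Cd away from Cb, which places Cc–H cis to Ca–H and trans to Cb–H (Cc S); Cd is controlled by the reversibility of the oxa-addition in the HCl-containing medium, which settles on the trans-2,3-disubstituted dihydrofuran (Cd S). The step needs folding to beat intermolecular radical coupling and needs a single arene site: millimolar dilution with slow addition serves the first, and for the second the two ortho sites of ring D are interchanged by rotation while the ring E and ring C carbons that could also reach Cc (six- and seven-membered closures) lie meta to their methoxy groups and are not activated.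

**Step 9**
Reactants: 18 methyl 3-hydroxy-5-methoxybenzoate; 19 2-bromo-1-(3,5-dimethoxyphenyl)ethan-1-one
Product: 20 methyl 3-[2-(3,5-dimethoxyphenyl)-2-oxoethoxy]-5-methoxybenzoate
Conditions: K2CO3, acetone, reflux
Reagents that add atoms: none
Why: Williamson ether synthesis of a phenoxide with a reactive alpha-bromo ketone.

**Step 10**
Reactants: 20 aryloxy ketone
Product: 21 methyl 3-(3,5-dimethoxyphenyl)-6-methoxybenzofuran-4-carboxylate
Conditions: Bi(OTf)3 (10 mol %), CH2Cl2, reflux
Reagents that add atoms: none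
Why: Lewis-acid-catalysed cyclodehydration of an alpha-aryloxy ketone (intramolecular Friedel–Crafts hydroxyalkylation, then loss of water) to a 3-arylbenzofuran; closure should occur para to the methoxy group, at the carbon between the ether oxygen and the ester, which places the ester at C4.

**Step 11**
Reactants: 21 3-arylbenzofuran ester; 22 4-bromoanisole
Product: 23 methyl 3-(3,5-dimethoxyphenyl)-6-methoxy-2-(4-methoxyphenyl)benzofuran-4-carboxylate
Conditions: Pd(OAc)2 (cat.), PCy3·HBF4 (cat.), PivOH (cat.), K2CO3, DMA, 110 °C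
Reagents that add atoms: none
Why: Palladium-catalysed direct C2–H arylation of a benzofuran by concerted metalation–deprotonation with pivalate as proton shuttle; C2–H is the only heteroaryl C–H present.

**Step 12**
Reactants: 23 2,3-diarylbenzofuran ester
Product: 24 [3-(3,5-dimethoxyphenyl)-6-methoxy-2-(4-methoxyphenyl)benzofuran-4-yl]methanol
Conditions: LiAlH4, THF, 0 °C
Reagents that add atoms: none
Why: Hydride reduction of an aryl ester to the benzylic alcohol, with no other reducible group present.

**Step 13**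
Reactants: 24 benzofuranylmethanol
Product: 25 3-(3,5-dimethoxyphenyl)-6-methoxy-2-(4-methoxyphenyl)benzofuran-4-carbaldehyde
Conditions: MnO2, CH2Cl2, rt
Reagents that add atoms: none
Why: Selective MnO2 oxidation of a benzylic alcohol, which stops at the aldehyde.

**Step 14**
Reactants: 25 benzofuran-4-carbaldehyde
Product: 26 3-(3,5-dimethoxyphenyl)-6-methoxy-2-(4-methoxyphenyl)-4-vinylbenzofuran
Conditions: Ph3PCH3Br, KOt-Bu, THF, 0 °C to rt
Reagents that add atoms: methyltriphenylphosphonium bromide, C[P+](c1ccccc1)(c1ccccc1)c1ccccc1.[Br-]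
Why: Wittig methylenation of a non-enolisable aryl aldehyde with the small unstabilised ylide, which should tolerate the neighbouring C3 aryl group.

**Step 15**
Reactants: 17 ring-closed bromide; 26 4-vinylbenzofuran
Product: 27 octamethyl ether of the target with ring D and ring G hydroxyls free (E-stilbene; Ca R; Cb S; Cc S; Cd S)
Conditions: Pd2(dba)3 (cat.), [HP(t-Bu)3]BF4 (cat.), Cy2NMe, dioxane, 70 °C
Reagents that add atoms: none
Why: Mizoroki–Heck reaction: zerovalent palladium carrying the bulky electron-rich phosphine inserts into the unhindered but electron-rich ring C bromide at moderate temperature, the terminal vinyl carbon takes up ring C and syn beta-hydride elimination gives the E-stilbene, while free phenols, the dihydrofuran and the four stereocentres are not involved.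

**Step 16**
Reactants: 27 octamethyl ether
Product: 28 CNP0339094.1 (Ca R; Cb S; Cc S; Cd S; E-stilbene)
Conditions: BBr3 (excess), CH2Cl2, −78 °C to rt; then H2O, 0 °C
Reagents that add atoms: none
Why: Lewis-acid cleavage of eight aryl methyl ethers, the standard last step for permethylated resveratrol oligomers; a reversible opening of the dihydrofuran at Cd can only re-close to the same trans ring because no other nucleophile reaches Cd, and Ca, Cb and Cc have no pathway for epimerisation.

**Compound list**

1 | 5-bromoresorcinol | Oc1cc(O)cc(Br)c1 | starting material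
2 | 1-bromo-3,5-bis(triisopropylsilyloxy)benzene | Brc1cc(O[Si](C(C)C)(C(C)C)C(C)C)cc(O[Si](C(C)C)(C(C)C)C(C)C)c1 | intermediate
3 | 1-(5-bromo-2-methoxyphenyl)ethan-1-one | COc1ccc(Br)cc1C(C)=O | starting material
4 | 3,5-bis(triisopropylsilyloxy)phenyllithium | [Li]c1cc(O[Si](C(C)C)(C(C)C)C(C)C)cc(O[Si](C(C)C)(C(C)C)C(C)C)c1 | intermediate
5 | 1-(5-bromo-2-methoxyphenyl)-1-[3,5-bis(triisopropylsilyloxy)phenyl]ethan-1-ol (racemic) | COc1ccc(Br)cc1C(C)(O)c1cc(O[Si](C(C)C)(C(C)C)C(C)C)cc(O[Si](C(C)C)(C(C)C)C(C)C)c1 | intermediate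
6 | 1-(5-bromo-2-methoxyphenyl)-1-[3,5-bis(triisopropylsilyloxy)phenyl]ethene | COc1ccc(Br)cc1C(=C)c1cc(O[Si](C(C)C)(C(C)C)C(C)C)cc(O[Si](C(C)C)(C(C)C)C(C)C)c1 | intermediate
7 | (R)-2-{2-(5-bromo-2-methoxyphenyl)-2-[3,5-bis(triisopropylsilyloxy)phenyl]ethyl}-4,4,5,5-tetramethyl-1,3,2-dioxaborolane | COc1ccc(Br)cc1[C@H](CB1OC(C)(C)C(C)(C)O1)c1cc(O[Si](C(C)C)(C(C)C)C(C)C)cc(O[Si](C(C)C)(C(C)C)C(C)C)c1 | intermediate
8 | (R)-2-(5-bromo-2-methoxyphenyl)-2-[3,5-bis(triisopropylsilyloxy)phenyl]ethan-1-ol | COc1ccc(Br)cc1[C@H](CO)c1cc(O[Si](C(C)C)(C(C)C)C(C)C)cc(O[Si](C(C)C)(C(C)C)C(C)C)c1 | intermediate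
9 | 4-methoxyphenylmagnesium bromide | COc1ccc([Mg]Br)cc1 | starting material
10 | (R)-2-(5-bromo-2-methoxyphenyl)-2-[3,5-bis(triisopropylsilyloxy)phenyl]acetaldehyde | COc1ccc(Br)cc1[C@H](C=O)c1cc(O[Si](C(C)C)(C(C)C)C(C)C)cc(O[Si](C(C)C)(C(C)C)C(C)C)c1 | intermediate
11 | (2R)-2-(5-bromo-2-methoxyphenyl)-1-(4-methoxyphenyl)-2-[3,5-bis(triisopropylsilyloxy)phenyl]ethan-1-ol, both C1 epimers | COc1ccc(Br)cc1[C@H](C(O)c1ccc(OC)cc1)c1cc(O[Si](C(C)C)(C(C)C)C(C)C)cc(O[Si](C(C)C)(C(C)C)C(C)C)c1 | intermediate
12 | pterostilbene, (E)-4-(3,5-dimethoxystyryl)phenol | COc1cc(OC)cc(/C=C/c2ccc(O)cc2)c1 | starting material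
13 | (E)-[4-(3,5-dimethoxystyryl)phenoxy]triisopropylsilane | COc1cc(OC)cc(/C=C/c2ccc(O[Si](C(C)C)(C(C)C)C(C)C)cc2)c1 | intermediate
14 | (1R,2S)-tetraarylethane, tris-TIPS ether (Ca R, Cb S) | COc1ccc(Br)cc1[C@H]([C@@H](c1ccc(OC)cc1)c1c(OC)cc(OC)cc1/C=C/c1ccc(O[Si](C(C)C)(C(C)C)C(C)C)cc1)c1cc(O[Si](C(C)C)(C(C)C)C(C)C)cc(O[Si](C(C)C)(C(C)C)C(C)C)c1 | intermediate
15 | (1R,2S)-tetraarylethane triphenol, precursor of the key step | COc1ccc(Br)cc1[C@H]([C@@H](c1ccc(OC)cc1)c1c(OC)cc(OC)cc1/C=C/c1ccc(O)cc1)c1cc(O)cc(O)c1 | intermediate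
16 | seven-membered-ring p-quinone methide (Ca R, Cb S, Cc S; ring D resorcinol restored) | COc1ccc(Br)cc1[C@H]1c2cc(O)cc(O)c2[C@H](c2cc(OC)cc(OC)c2[C@@H]1c1ccc(OC)cc1)C=C1C=CC(=O)C=C1 | intermediate
17 | ring-closed bromide, product of the key step (Ca R, Cb S, Cc S, Cd S) | COc1ccc(Br)cc1[C@H]1c2cc(O)cc3c2[C@H](c2cc(OC)cc(OC)c2[C@@H]1c1ccc(OC)cc1)[C@@H](c1ccc(O)cc1)O3 | intermediate
18 | methyl 3-hydroxy-5-methoxybenzoate | COC(=O)c1cc(O)cc(OC)c1 | starting material
19 | 2-bromo-1-(3,5-dimethoxyphenyl)ethan-1-one | COc1cc(OC)cc(C(=O)CBr)c1 | starting material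
20 | methyl 3-[2-(3,5-dimethoxyphenyl)-2-oxoethoxy]-5-methoxybenzoate | COC(=O)c1cc(OC)cc(OCC(=O)c2cc(OC)cc(OC)c2)c1 | intermediate
21 | methyl 3-(3,5-dimethoxyphenyl)-6-methoxybenzofuran-4-carboxylate | COC(=O)c1cc(OC)cc2occ(-c3cc(OC)cc(OC)c3)c12 | intermediate
22 | 4-bromoanisole | COc1ccc(Br)cc1 | starting material
23 | methyl 3-(3,5-dimethoxyphenyl)-6-methoxy-2-(4-methoxyphenyl)benzofuran-4-carboxylate | COC(=O)c1cc(OC)cc2oc(-c3ccc(OC)cc3)c(-c3cc(OC)cc(OC)c3)c12 | intermediate
24 | [3-(3,5-dimethoxyphenyl)-6-methoxy-2-(4-methoxyphenyl)benzofuran-4-yl]methanol | OCc1cc(OC)cc2oc(-c3ccc(OC)cc3)c(-c3cc(OC)cc(OC)c3)c12 | intermediate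
25 | 3-(3,5-dimethoxyphenyl)-6-methoxy-2-(4-methoxyphenyl)benzofuran-4-carbaldehyde | O=Cc1cc(OC)cc2oc(-c3ccc(OC)cc3)c(-c3cc(OC)cc(OC)c3)c12 | intermediate
26 | 3-(3,5-dimethoxyphenyl)-6-methoxy-2-(4-methoxyphenyl)-4-vinylbenzofuran | C=Cc1cc(OC)cc2oc(-c3ccc(OC)cc3)c(-c3cc(OC)cc(OC)c3)c12 | intermediate
27 | octamethyl ether of the target (ring D and ring G OH free) | COc1ccc(-c2oc3cc(OC)cc(/C=C/c4ccc(OC)c([C@H]5c6cc(O)cc7c6[C@H](c6cc(OC)cc(OC)c6[C@@H]5c5ccc(OC)cc5)[C@@H](c5ccc(O)cc5)O7)c4)c3c2-c2cc(OC)cc(OC)c2)cc1 | intermediate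
28 | CNP0339094.1 | Oc1ccc(-c2oc3cc(O)cc(/C=C/c4ccc(O)c([C@H]5c6cc(O)cc7c6[C@H](c6cc(O)cc(O)c6[C@@H]5c5ccc(O)cc5)[C@@H](c5ccc(O)cc5)O7)c4)c3c2-c2cc(O)cc(O)c2)cc1 | target

**Step count**

Total step count: 16. Longest linear sequence: 9 steps (1, 2, 3, 4, 6, 7, 8, 15, 16).

**Steps most likely to fail**

**Step 8.** Three processes threaten this step. Intermolecular coupling of two ring G phenoxyl radicals may outrun the folding. Ring D may be oxidised further. The arm may be attacked with poor facial selectivity at Cc.

The fallback uses known chemistry only; it sets out from 14 and comes back at 17. Oxidative cleavage of the stilbene (OsO4 cat., KHSO5, DMF) gives the ring F benzoic acid F1. Intramolecular Friedel–Crafts acylation of ring D ((CF3CO)2O, CH2Cl2), the classical dibenzosuberone closure, makes the D–Cc bond and gives the seven-membered ketone F2. 4-(Triisopropylsilyloxy)benzylmagnesium chloride adds to it to give the tertiary alcohol F3, which catalytic TsOH dehydrates to the benzylidene compound F4. TBAF/AcOH releases the benzylidene triphenol F5. Catalytic TsOH in CH2Cl2 then protonates the electron-rich alkene at Cc to the conjugate acid of quinone methide 16. The neighbouring hydroxyl closes this to 17, with Cc and Cd set under equilibrating conditions.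

**Step 6.** The cation may be captured by the stilbene alkene or by the carbon between the two methoxy groups. It may lose the Ca proton to give a triarylethene. It may also be attacked with low facial selectivity.

The fallback sets out from 11 and comes back at 14; the arm is built after the C–C bond instead of being carried in. Commercial 3,5-dimethoxybenzyl bromide, an arene of the same nucleophilicity without an alkene, takes the place of 13 under the same catalysis. This gives the bromomethyl tetraarylethane F6. A Michaelis–Arbuzov reaction with P(OEt)3 gives the benzylic phosphonate F7. Horner–Wadsworth–Emmons olefination with 4-(triisopropylsilyloxy)benzaldehyde (NaH, THF) installs the E-styryl arm and delivers 14.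

**Step 4.** Enolisation of aldehyde 10 before or during the addition would erode the Ca configuration. The loss would be carried silently through steps 6 to 8 as lower enantiomeric purity.

The fallback replaces reliance on the transferred configuration by a classical resolution at the first rigid diphenol; it sets out from 17 and comes back to 17. (S)-1-Phenylethyl isocyanate (Et3N cat., CH2Cl2) converts both phenols into carbamates. The bis-carbamate F8 of 17 is separated by chromatography or crystallisation from the diastereomeric bis-carbamate F9 of the mirror-image core. K2CO3 in MeOH then releases enantiopure 17.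

**Further compounds**

F1 | step 8 | 2-[(1S,2R)-tetraarylethyl]-3,5-dimethoxybenzoic acid, ring F acid with ring D bis-TIPS (Ca R, Cb S) | COc1ccc(Br)cc1[C@H]([C@@H](c1ccc(OC)cc1)c1c(OC)cc(OC)cc1C(=O)O)c1cc(O[Si](C(C)C)(C(C)C)C(C)C)cc(O[Si](C(C)C)(C(C)C)C(C)C)c1
F2 | step 8 | seven-membered diaryl ketone, Cc as C=O (Ca R, Cb S) | COc1ccc(Br)cc1[C@H]1c2cc(O[Si](C(C)C)(C(C)C)C(C)C)cc(O[Si](C(C)C)(C(C)C)C(C)C)c2C(=O)c2cc(OC)cc(OC)c2[C@@H]1c1ccc(OC)cc1
F3 | step 8 | tertiary alcohol at Cc bearing the 4-(triisopropylsilyloxy)benzyl group (Ca R, Cb S, Cc unassigned) | COc1ccc(Br)cc1[C@H]1c2cc(O[Si](C(C)C)(C(C)C)C(C)C)cc(O[Si](C(C)C)(C(C)C)C(C)C)c2C(O)(Cc2ccc(O[Si](C(C)C)(C(C)C)C(C)C)cc2)c2cc(OC)cc(OC)c2[C@@H]1c1ccc(OC)cc1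
F4 | step 8 | benzylidene compound, Cc=Cd exocyclic alkene, tris-TIPS (Ca R, Cb S) | COc1ccc(Br)cc1[C@H]1c2cc(O[Si](C(C)C)(C(C)C)C(C)C)cc(O[Si](C(C)C)(C(C)C)C(C)C)c2C(=Cc2ccc(O[Si](C(C)C)(C(C)C)C(C)C)cc2)c2cc(OC)cc(OC)c2[C@@H]1c1ccc(OC)cc1
F5 | step 8 | benzylidene triphenol (Ca R, Cb S) | COc1ccc(Br)cc1[C@H]1c2cc(O)cc(O)c2C(=Cc2ccc(O)cc2)c2cc(OC)cc(OC)c2[C@@H]1c1ccc(OC)cc1
F6 | step 6 | (1R,2S)-tetraarylethane with CH2Br in place of the styryl arm | COc1ccc(Br)cc1[C@H]([C@@H](c1ccc(OC)cc1)c1c(OC)cc(OC)cc1CBr)c1cc(O[Si](C(C)C)(C(C)C)C(C)C)cc(O[Si](C(C)C)(C(C)C)C(C)C)c1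
F7 | step 6 | (1R,2S)-tetraarylethane with CH2P(O)(OEt)2 in place of the styryl arm | COc1ccc(Br)cc1[C@H]([C@@H](c1ccc(OC)cc1)c1c(OC)cc(OC)cc1CP(=O)(OCC)OCC)c1cc(O[Si](C(C)C)(C(C)C)C(C)C)cc(O[Si](C(C)C)(C(C)C)C(C)C)c1
F8 | step 4 | bis[(S)-1-phenylethylcarbamate] of 17 | COc1ccc(Br)cc1[C@H]1c2cc(OC(=O)N[C@@H](C)c3ccccc3)cc3c2[C@H](c2cc(OC)cc(OC)c2[C@@H]1c1ccc(OC)cc1)[C@@H](c1ccc(OC(=O)N[C@@H](C)c2ccccc2)cc1)O3
F9 | step 4 | bis[(S)-1-phenylethylcarbamate] of the enantiomer of 17 | COc1ccc(Br)cc1[C@@H]1c2cc(OC(=O)N[C@@H](C)c3ccccc3)cc3c2[C@@H](c2cc(OC)cc(OC)c2[C@H]1c1ccc(OC)cc1)[C@H](c1ccc(OC(=O)N[C@@H](C)c2ccccc2)cc1)O3
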